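If each second substrate takes one coupling partner, each target one and each over-reaction product two, then the number to carry is the spare partner, a stoichiometric budget: the partner charged less the second substrate charged, per starting material charged. 75.0% is what this flask holds, against 43.9% in the alder run and 85.0% in the ash run.

the same everywhere: starting material 0.072 M
- alder: coupling partner 0.046 M; second substrate 0.0144 M; run made earlier
- larch: coupling partner 0.10 M; second substrate 0.0144 M; run made earlier
- ash: coupling partner 0.0684 M; second substrate 0.0072 M; run made earlier
- flask: coupling partner 0.0684 M; second substrate 0.0144 M; time 3.0 h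

| run | time / h | over-reaction product / % | target / % |
|---|---|---|---|
| alder | 0.833 | 5.8 | 20.9 |
| alder | 1.00 | 7.5 | 20.8 |
| alder | 1.33 | 8.3 | 20.9 |
| alder | 1.50 | 9.5 | 20.5 |
| alder | 2.00 | 10.6 | 18.7 |
| alder | 2.50 | 11.4 | 17.5 |
| larch | 0.833 | 26.7 | 29.9 |
| larch | 1.00 | 29.4 | 27.9 |
| larch | 1.33 | 34.6 | 25.9 |
| larch | 1.50 | 35.6 | 23.9 |
| larch | 2.00 | 39.5 | 21.1 |
| larch | 2.50 | 42.3 | 18.5 |
| ash | 0.833 | 16.2 | 27.6 |
| ash | 1.00 | 17.6 | 27.4 |
| ash | 1.33 | 21.7 | 26.2 |
| ash | 2.00 | 26.2 | 21.9 |
| ash | 2.50 | 27.4 | 19.2 |

(scatter of a reading: 0.5 percentage points)

- time up to 3.0 h at which over-reaction product stands highest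
- the amount of over-reaction product, in percent of the starting material charged, at that time
- the first time at which over-reaction product reaches 12%, in the same percent



In the ash run, over-reaction product gains 5.5 percentage points between 0.833 h and 1.33 h but 1.2 points between 2.00 h and 2.50 h, windows of about equal length, so its pace reads 4.58 times lower, with a late gain that carries the scatter of 0.5 points. If the pace follows [coupling partner][target], the slowing has two factors from the first reading to the last. Counting the second substrate as spent, I take unspent partner in the ash run as spare partner less target less twice over-reaction product; it reads 25.0% and then 11.0%, a factor of 2.27, and target falls by a factor of 1.44.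

With that accumulated slowing in the readings, I reckon the late flask by its budget. The part of the spare partner outside over-reaction product stands at 21.1% in alder and 30.2% in ash at 2.50 h. Weighted by spare partner, this flask gets 28.0%, which gives 23.5% then. The product still rises at the last ash reading, so I put the peak at the end, 3.0 h, and adding the late ash gain makes it 24.7%. The same weighting gives 13.7% at 0.833 h, above 12%, so I put that level earlier in this flask.

The forecast gives 22% at 3 h, lower than my figure, and 12% at 0.8 h, noting that “Product only creeps upward, with no sign of being consumed”.

The flask gives 24.9% at 3.00 h and reaches 12% at 0.729 h.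

    starting material + coupling partner ⇌ target (K = 51.0 /M, k = 0.00648 /M/s)
    second substrate + coupling partner → second product (k = 0.0293 /M/s)
    coupling partner + target → over-reaction product (k = 0.00738 /M/s)

In this flask, second substrate stands at 0.807% of its charge at 3.00 h, close to what subtracting the whole charge supposed. Outside over-reaction product, the spare partner of 75.0% in this flask leaves 25.3% at that time.

With 0.0058 M of second substrate, the neighbour flask has 86.9% spare partner, so the same outside part gives 30.8%. The computed result there is 30.1%.

(All runs come from a simulation for substances that don't exist; the scatter is artificial.)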